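**Retrosynthetic overview**

1. The target is 4-bromo-5-(dibromomethylidene)-3-[(1R)-1-hydroxybutyl]furan-2(5H)-one. Its only ring, the furanone O1–C2–C3–C4–C5, is closed in the last step.
2. Enabling feature: ring carbon C5 carries both the ring oxygen O1 and the exocyclic C6Br2 carbon (a gem-dibromo enol lactone), and C2 and C5 sit cis on the C3=C4(Br) bond. This is the retron of a 5-exo-dig bromolactonisation of a bromoalkyne, so O1–C5 is cut to the acyclic (E)-3-bromo-2-en-4-ynoic acid 8. Because C6 ends with two identical bromines, no exocyclic alkene geometry has to be controlled.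
3. The C4–C5 bond of 8 comes from a site-selective mono-Sonogashira coupling of the gem-dibromoacrylate 5 with trimethylsilylacetylene.
4. Compound 5 (the C3–C1' bond, the (R)-carbinol and the C4Br2 unit) comes from a catalytic asymmetric three-component bromo-aldol of methyl 3-bromopropiolate, TMSBr and butanal.
5. Ring order: no ring exists before step 5. Step 5 forms the furanone ring together with both C6–Br bonds, on the unprotected hydroxy acid.

Key step: step 5

Assumption: the catalyst antipode in step 2 is chosen by the usual aldehyde-binding model of oxazaborolidinium ions; whichever one gives the drawn configuration is meant.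

**Route**

Step 1
Reactants: 1 methyl propiolate
Product: 2 methyl 3-bromopropiolate
Conditions: NBS (1.1 equiv), AgNO3 (10 mol%), acetone, rt, dark
Reagents that add atoms: N-bromosuccinimide, O=C1CCC(=O)N1Br
Why: Silver-catalysed electrophilic bromination of a terminal alkyne through the silver acetylide is a standard route to 1-bromoalkynes and tolerates the ester.

Step 2
Reactants: 2 methyl 3-bromopropiolate; 3 butanal
Product: 5 methyl (R)-3,3-dibromo-2-[1-(trimethylsilyloxy)butyl]acrylate, via silyl allenolate 4 (not isolated)
Conditions: TMSBr (1.3 equiv), diphenylprolinol-derived B-(o-tolyl)oxazaborolidinium triflimide (20 mol%, the enantiomer that delivers the (R)-carbinol), CH2Cl2, −78 → −40 °C; pH 7 buffer work-up, Et3N-deactivated silica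
Reagents that add atoms: bromotrimethylsilane, C[Si](C)(C)Br
Why: In this catalytic asymmetric three-component halo-aldol (β-halo Morita–Baylis–Hillman-type reaction), 1,4-addition of TMSBr to the ynoate should give the β,β-dibromo silyl allenolate 4, which has no alkene geometry because both γ-substituents are bromine, and 4 should add in a Mukaiyama-type aldol with silyl transfer to the butanal bound to the chiral Lewis acid, whose shielding of one aldehyde face sets the (R)-carbinol centre.

Step 3
Reactants: 5 methyl (R)-3,3-dibromo-2-[1-(trimethylsilyloxy)butyl]acrylate; 6 trimethylsilylacetylene (1.05 equiv, slow addition)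
Product: 7 methyl (2E)-3-bromo-5-(trimethylsilyl)-2-[(1R)-1-(trimethylsilyloxy)butyl]pent-2-en-4-ynoate
Conditions: Pd(PPh3)4 (5 mol%), CuI (10 mol%), Et3N, THF, 0 °C → rt
Reagents that add atoms: none
Why: In this site-selective mono-Sonogashira coupling of a 1,1-dibromoalkene, oxidative addition should occur at the C–Br bond that is trans to the bulkier CH(OSiMe3)Pr branch and cis to the flat, palladium-coordinating ester (the trans-selective monocoupling rule for 1,1-dibromoalkenes), and coupling with retention places the alkyne cis to the ester.

Step 4
Reactants: 7 methyl (2E)-3-bromo-5-(trimethylsilyl)-2-[(1R)-1-(trimethylsilyloxy)butyl]pent-2-en-4-ynoate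
Product: 8 (2E)-3-bromo-2-[(1R)-1-hydroxybutyl]-5-(trimethylsilyl)pent-2-en-4-ynoic acid
Conditions: Me3SnOH (4 equiv), 1,2-dichloroethane, 70 °C; then 1 M HCl, THF, 0 °C → rt
Reagents that add atoms: trimethyltin hydroxide, C[Sn](C)(C)O
Why: Trimethyltin hydroxide should cleave the methyl ester under neutral conditions, which avoids addition–elimination of hydroxide at the β-bromo enynoate, and the dilute acid work-up should remove the labile O–SiMe3 group while the C(sp)–SiMe3 group, the alkene geometry and the non-enolisable carbinol centre stay untouched.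

Step 5
Reactants: 8 (2E)-3-bromo-2-[(1R)-1-hydroxybutyl]-5-(trimethylsilyl)pent-2-en-4-ynoic acid
Product: 10 4-bromo-5-(dibromomethylidene)-3-[(1R)-1-hydroxybutyl]furan-2(5H)-one, via bromoalkyne acid 9 (not isolated)
Conditions: NBS (2.3 equiv), AgNO3 (15 mol%), acetone, 0 °C → rt, dark; aq. Na2S2O3 work-up
Reagents that add atoms: N-bromosuccinimide, O=C1CCC(=O)N1Br
Why: Silver(I) should convert the C≡C–SiMe3 terminus into a silver acetylide that NBS brominates to bromoalkyne 9, after which Ag+ or a second Br+ activates the C5≡C6 π-bond and the carboxyl oxygen adds anti to C5, the resulting vinyl-silver or bromonium species being bromodemetalated or opened to give the C6Br2 enol lactone. The closest known reaction types are the silver-catalysed desilylative bromination of silylalkynes with NBS and the halolactonisation of (Z)-2-en-4-ynoic acids and ω-haloalkynoic acids to haloylidene lactones. The furanone ring closes in the 5-exo-dig mode by forming the O1–C5 bond. No new stereocentre arises: C6 carries two identical bromines, so the anti addition leaves no alkene geometry, and the (R)-carbinol is not exposed to ionising or strongly basic conditions. The step needs 5-exo attack at C5 over 6-endo attack at C6 (which would give an isomeric tribromo-2-pyranone) and carboxyl over hydroxyl participation. The first is secured by the bromine on C6, which directs oxygen nucleophiles to the distal alkyne carbon as in metal-catalysed additions to haloalkynes, together with the (E)-alkene that holds the carboxyl next to C5; the second by the hydroxybutyl group lying on the far side of the C3=C4 bond, out of reach of the alkyne.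

**Compound list**

1 | methyl propiolate | C#CC(=O)OC | starting material
2 | methyl 3-bromopropiolate | BrC#CC(=O)OC | intermediate
3 | butanal | CCCC=O | starting material
4 | (3,3-dibromo-1-methoxypropa-1,2-dien-1-yl)oxytrimethylsilane (silyl allenolate) | COC(O[Si](C)(C)C)=C=C(Br)Br | intermediate (not isolated)
5 | methyl (R)-3,3-dibromo-2-[1-(trimethylsilyloxy)butyl]acrylate | CCC[C@@H](O[Si](C)(C)C)C(C(=O)OC)=C(Br)Br | intermediate
6 | trimethylsilylacetylene | C#C[Si](C)(C)C | starting material
7 | methyl (2E)-3-bromo-5-(trimethylsilyl)-2-[(1R)-1-(trimethylsilyloxy)butyl]pent-2-en-4-ynoate | CCC[C@@H](O[Si](C)(C)C)/C(C(=O)OC)=C(\Br)C#C[Si](C)(C)C | intermediate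
8 | (2E)-3-bromo-2-[(1R)-1-hydroxybutyl]-5-(trimethylsilyl)pent-2-en-4-ynoic acid | CCC[C@@H](O)/C(C(=O)O)=C(\Br)C#C[Si](C)(C)C | intermediate
9 | (2E)-3,5-dibromo-2-[(1R)-1-hydroxybutyl]pent-2-en-4-ynoic acid (bromoalkyne acid) | CCC[C@@H](O)/C(C(=O)O)=C(\Br)C#CBr | intermediate (not isolated)
10 | 4-bromo-5-(dibromomethylidene)-3-[(1R)-1-hydroxybutyl]furan-2(5H)-one | CCC[C@@H](O)C1=C(Br)C(=C(Br)Br)OC1=O | target

**Step count and risks**

Total step count: 5. Longest linear sequence: 5 steps (1 → 2 → 5 → 7 → 8 → 10).

Steps most likely to fail:

1. Step 3. Oxidative addition may occur at the wrong C–Br bond, or both bromides may be alkynylated, so that the alkyne is not placed cleanly cis to the ester. Fallback (sets out from 5, returns at 7): 5 is treated with i-PrMgCl·LiCl in THF at −78 °C. Ester-directed Br/Mg exchange, with the carbonyl oxygen chelating magnesium, should give the alkenylmagnesium carbenoid methyl (2E)-3-bromo-3-(chloromagnesio)-2-[(1R)-1-(trimethylsilyloxy)butyl]acrylate F1. Quenching with iodine at −78 °C should give methyl (2Z)-3-bromo-3-iodo-2-[(1R)-1-(trimethylsilyloxy)butyl]acrylate F2, with iodine cis to the ester. Chemoselective Sonogashira coupling of the C–I bond of F2 with 6 (Pd(PPh3)4, CuI, Et3N, THF, 0 °C) then leads to 7 with the geometry fixed by chelation instead of by steric site selection.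

2. Step 2. Bromide transfer from TMSBr to the bromo-ynoate may be sluggish, or the catalyst may discriminate the aldehyde faces poorly, giving low conversion or low enantiomeric purity. Fallback (sets out from 2 and 3, returns at 5): a racemic bromo-aldol promoted by MgBr2·OEt2 (CH2Cl2, 0 °C) should give racemic methyl 3,3-dibromo-2-(1-hydroxybutyl)acrylate F3. Dess–Martin oxidation gives the ketone methyl 3,3-dibromo-2-butanoylacrylate F4. Corey–Bakshi–Shibata reduction with (S)-Me-CBS and catecholborane (toluene, −78 °C), with the tetrasubstituted alkenyl group as the large substituent, should give methyl (R)-3,3-dibromo-2-(1-hydroxybutyl)acrylate F5. Silylation with TMSCl and imidazole then gives 5. The stereocentre is thus set by reagent-controlled ketone reduction instead of by the aldol event.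

3. Step 5. Silver-catalysed cyclisation may start before the alkyne is brominated, protodemetalation may compete with bromination, or part of the material may close in the 6-endo mode or be over-brominated. Fallback (sets out from 8, returns at 10): 8 is treated with only 1.05 equiv of NBS and catalytic AgNO3, and the bromoalkyne acid 9 is isolated. Gold(I)-catalysed cycloisomerisation (Ph3PAuCl/AgOTf, CH2Cl2, rt; 5-exo-dig anti oxyauration, then protodeauration) should give (5Z)-4-bromo-5-(bromomethylidene)-3-[(1R)-1-hydroxybutyl]furan-2(5H)-one F6. Addition of Br2 (CH2Cl2, 0 °C) across the exocyclic enol-ester double bond gives 4,5-dibromo-5-(dibromomethyl)-3-[(1R)-1-hydroxybutyl]furan-2(5H)-one F7 as a mixture of C5 epimers. Dehydrobromination with Et3N (CH2Cl2, 0 °C) then gives 10, so that ring closure and the second C6 bromination are separated.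

**Further compounds**

F1 | step 3 | methyl (2E)-3-bromo-3-(chloromagnesio)-2-[(1R)-1-(trimethylsilyloxy)butyl]acrylate | CCC[C@@H](O[Si](C)(C)C)/C(C(=O)OC)=C(\Br)[Mg]Cl
F2 | step 3 | methyl (2Z)-3-bromo-3-iodo-2-[(1R)-1-(trimethylsilyloxy)butyl]acrylate | CCC[C@@H](O[Si](C)(C)C)/C(C(=O)OC)=C(\Br)I
F3 | step 2 | racemic methyl 3,3-dibromo-2-(1-hydroxybutyl)acrylate | CCCC(O)C(C(=O)OC)=C(Br)Br
F4 | step 2 | methyl 3,3-dibromo-2-butanoylacrylate | CCCC(=O)C(C(=O)OC)=C(Br)Br
F5 | step 2 | methyl (R)-3,3-dibromo-2-(1-hydroxybutyl)acrylate | CCC[C@@H](O)C(C(=O)OC)=C(Br)Br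
F6 | step 5 | (5Z)-4-bromo-5-(bromomethylidene)-3-[(1R)-1-hydroxybutyl]furan-2(5H)-one | CCC[C@@H](O)C1=C(Br)/C(=C/Br)OC1=O
F7 | step 5 | 4,5-dibromo-5-(dibromomethyl)-3-[(1R)-1-hydroxybutyl]furan-2(5H)-one (C5 epimers) | CCC[C@@H](O)C1=C(Br)C(Br)(C(Br)Br)OC1=O
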